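A gain of 0.586 d⁻¹ in r, the ratio of substrate to target, is what the maple and birch readings show on average from 5.00 d to 20.0 d, as the target fades and substrate returns.

| flask | substrate | reagent | remark | time |
|---|---|---|---|---|
| maple | 0.087 M | 0.085 M | run made earlier |  |
| birch | 0.087 M | 0.13 M | run made earlier |  |
| flask | 0.087 M | 0.0609 M |  | 15 d |

| run | time / d | target / % | substrate / % |
|---|---|---|---|
| maple | 0.333 | 18.1 | 81.3 |
| maple | 0.625 | 22.9 | 77.0 |
| maple | 1.25 | 25.0 | 75.5 |
| maple | 2.50 | 21.6 | 78.5 |
| maple | 5.00 | 16.1 | 83.8 |
| maple | 10.0 | 11.0 | 89.0 |
| maple | 20.0 | 7.1 | 93.1 |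
| birch | 0.333 | 24.3 | 75.6 |
| birch | 0.625 | 29.5 | 71.2 |
| birch | 1.25 | 29.9 | 69.8 |
| birch | 2.50 | 25.0 | 75.1 |
| birch | 5.00 | 18.6 | 81.9 |
| birch | 10.0 | 12.1 | 88.5 |
| birch | 20.0 | 6.6 | 92.8 |

(each reading ± 0.3 percentage points)

- what was read earlier has a scatter of 0.3 percentage points, one standard deviation

* the best time, 15 d at the latest, for target
* the amount of target, in percent of the substrate charged, at that time
* the first time at which target reaches 6.2%, in the same percent, in d

Run each tail line back to zero time and multiply its intercept by the reagent charge c: you get 0.194 M for maple and 0.192 M for birch, so with b = 0.193 M and g for that gain you can write r = b/c + gt at time t. The doubling time τ = b/(cg), in which r doubles its zero-time value, is 5.40 d for the flask.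

Turn the reagent first. At the flask's charge the line starts at 3.16, and since target is 1/(1+r) of the charge and both runs read their highest at 1.25 d, I expect 20.4% at that time in the flask, against the maple reading of 25.0%.

Then turn the time. The limit of 15 d lies far beyond that peak, so it should leave the best unchanged. It spans 2.78 doubling times, which puts the flask's target at 7.73% at the end.

The forecast, which also reads the tails as lines “with an intercept inversely proportional to the reagent charged”, gives 19.3% at 1.3 d, below my figure, and reaches 6.2% at 0.115 d.

The flask gives 20.8% at 1.25 d and reaches 6.2% at 0.0988 d, so the forecast's first time is high by a factor of 1.16. Changing just the reagent takes the maple peak from 24.8% to 20.8%, while changing just the time leaves it at 24.8%.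

    substrate + reagent ⇌ target (K = 18.6 L mol⁻¹, k = 0.00870 L mol⁻¹ min⁻¹)
    2 reagent → self-condensation product (k = 0.0100 L mol⁻¹ min⁻¹)

The relaxation half-life of the reversible step by itself, 0.400 d at 15.0 d, is short against the 15 d of the flask, the picture of a pre-equilibrium, and the flask then holds 7.83% target. In the same flask with 0.024 M of reagent, τ is 13.7 d, so the line gives 5.61% at 15 d, and that flask holds 6.12%.

The runs come from a simulation with made-up constants; the scatter is artificial.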